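**Strategy.** Ring C (O1–C2–C3–C4–C4a–C8a) is cut into two three-atom halves. O1–C2–C3 is the ambident enolate of a B-ring arylacetaldehyde, and C4–C4a–C8a is a 2-fluorobenzoyl chloride. The key step exploits that C4 hangs on C4a, ortho to C8a of ring A. A temporary C4 carbonyl is first the acyl electrophile for C3 and then activates C8a–F towards O1. One base-mediated operation (O-acylation, O-to-C acyl shift, SNAr) thus forms C3–C4 and O1–C8a and gives an isoflavone. The same carbonyl later activates C7–F (para) for oxygen introduction and labilises C3 for a dynamic kinetic transfer hydrogenation that sets (3S). Hydrogenolysis finally erases it.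

Key step: step 5

Remark: isoflavan numbering is used (O1, C2, C3, C4, C4a, C5–C8, C8a; B ring primed). The only stereocentre of the target, C3, is S. Compounds 1 and 3 are taken as commercial.

Step 1
Reactants: 1 2,4-difluoro-3-methoxybenzoic acid
Product: 2 2,4-difluoro-3-methoxybenzoyl chloride
Conditions: (COCl)2, cat. DMF, CH2Cl2, 0 °C → rt
Reagents that add atoms: oxalyl chloride, O=C(Cl)C(=O)Cl
Why: Vilsmeier-type activation of the acid should give the acid chloride, and the aryl fluorides and the methyl ether are inert to it.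

Step 2
Reactants: 3 2,4,5-trimethoxybenzaldehyde
Product: 7 3-hydroxy-2,4,5-trimethoxybenzaldehyde, via lithium amino alkoxide 4 (not isolated), via ring-lithiated amino alkoxide 5 (not isolated), via dimethyl arylboronate 6 (not isolated)
Conditions: N-methylpiperazine, n-BuLi, THF, −20 °C, then 3; n-BuLi, −20 → 0 °C; B(OMe)3, −78 °C → rt; 30% H2O2, aq NaOH, 0 °C; aq NH4Cl
Reagents that add atoms: hydrogen peroxide, OO; for the intermediates 4–6 only: N-methylpiperazine, CN1CCNCC1; n-butyllithium, [Li]CCCC; trimethyl borate, COB(OC)OC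
Why: Directed ortho-metalation with in situ protection: the lithium amide adds to the aldehyde to give the bulky anionic α-amino alkoxide 4, which masks CHO and shields C6, so n-BuLi should remove the C3 proton between the 2- and 4-methoxy groups, and borylation with basic peroxide oxidation (aryl shift from boron to oxygen) gives the phenol while aqueous work-up releases the aldehyde.

Step 3
Reactants: 7 3-hydroxy-2,4,5-trimethoxybenzaldehyde
Product: 8 3-(benzyloxy)-2,4,5-trimethoxybenzaldehyde
Conditions: BnBr, K2CO3, DMF, 60 °C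
Reagents that add atoms: benzyl bromide, BrCc1ccccc1
Why: Williamson ether synthesis on the only acidic OH, which puts on a group that the final hydrogenolysis removes.

Step 4
Reactants: 8 3-(benzyloxy)-2,4,5-trimethoxybenzaldehyde
Product: 10 2-[3-(benzyloxy)-2,4,5-trimethoxyphenyl]acetaldehyde, via methyl enol ether 9 (not isolated)
Conditions: Ph3P(CH2OMe)Cl, KOtBu, THF, 0 °C → rt; then 2 M aq HCl, THF, rt; used without storage
Reagents that add atoms: (methoxymethyl)triphenylphosphonium chloride, COC[P+](c1ccccc1)(c1ccccc1)c1ccccc1.[Cl-]; water, O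
Why: Wittig methoxymethylenation followed by acid hydrolysis of the electron-rich enol ether is the standard one-carbon homologation of an aryl aldehyde, and the benzyl and methyl ethers survive dilute acid.

Step 5
Reactants: 2 2,4-difluoro-3-methoxybenzoyl chloride; 10 2-[3-(benzyloxy)-2,4,5-trimethoxyphenyl]acetaldehyde
Product: 13 3-[3-(benzyloxy)-2,4,5-trimethoxyphenyl]-7-fluoro-8-methoxy-4H-chromen-4-one, via enol ester 11 (not isolated), via oxopropanal enolate 12 (not isolated)
Conditions: Cs2CO3 (3 equiv), DMAP (20 mol %), 4 Å MS, MeCN, slow addition of 10 to 2 at 0 °C, then 80 °C, one pot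
Reagents that add atoms: none
Why: Proposed new method: base and DMAP should first acylate the acidic arylacetaldehyde 10 on oxygen to enol ester 11, an active ester whose leaving group is about as good as a phenoxide, so DMAP reopens it to an acylpyridinium/enolate pair and the slower but irreversible C-acylation at C3 drains the mixture into the carbonate-deprotonated 12 (bond C3–C4). The enolate oxygen O1 of 12 then attacks C8a, a vinylogous acyl fluoride carbon ortho to the new C4 ketone, and expels fluoride (bond O1–C8a). The pyranone ring, the only ring formed, closes by a 6-endo-trig addition–elimination (SNAr). The closest known reaction types are the one-pot C-acylation/fluoride displacement of 1,3-dicarbonyl enolates with 2-fluorobenzoyl chlorides that gives chromones, the Grohe–Heitzer cycloaracylation of quinolone chemistry and the Steglich-type O-to-C acyl transfer, and what is new is an aldehyde enolate as the three-atom partner. No stereocentre is created, because C3 is sp2 in 13. The step needs C- over O-acylation (secured by the reversible O-acylation and the irreversible ring closure), C8a–F over C7–F (only C8a lies within reach of O1 in a six-membered transition state) and acylation over aldol self-condensation (slow addition of 10 to the acylating agent).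

Step 6
Reactants: 13 3-[3-(benzyloxy)-2,4,5-trimethoxyphenyl]-7-fluoro-8-methoxy-4H-chromen-4-one
Product: 14 7-(benzyloxy)-3-[3-(benzyloxy)-2,4,5-trimethoxyphenyl]-8-methoxy-4H-chromen-4-one
Conditions: BnOH, Cs2CO3, dry DMSO, 70 °C; 1 M HCl work-up
Reagents that add atoms: benzyl alcohol, OCc1ccccc1
Why: Nucleophilic aromatic substitution (addition–elimination): C7–F is para to the C4 carbonyl through C4a and is the only leaving group left on ring A, and competing alkoxide addition at C2 is reversible whereas loss of fluoride is not.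

Step 7
Reactants: 14 7-(benzyloxy)-3-[3-(benzyloxy)-2,4,5-trimethoxyphenyl]-8-methoxy-4H-chromen-4-one
Product: 16 (3S,4S)-7-(benzyloxy)-3-[3-(benzyloxy)-2,4,5-trimethoxyphenyl]-8-methoxychroman-4-ol (3,4-cis), via racemic isoflavanone 15 (not isolated)
Conditions: RuCl[(S,S)-TsDPEN](p-cymene) or its tethered analogue (5 mol %), HCO2H/Et3N 5:2, EtOAc, 45 °C
Reagents that add atoms: none
Why: Noyori–Ikariya asymmetric transfer hydrogenation run as a cascade with dynamic kinetic resolution: Ru–H should add 1,4 to the enone to give racemic 15, whose C3 epimerises fast through the enol in the amine medium, and the (S,S)-catalyst, which gives S carbinols from aryl ketones, reduces the matched (3S)-ketone faster with hydride delivery anti to the C3 aryl group, so the catalyst sets C4 (S) and the cis-selective resolution sets C3 (S).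

Step 8
Reactants: 16 (3S,4S)-7-(benzyloxy)-3-[3-(benzyloxy)-2,4,5-trimethoxyphenyl]-8-methoxychroman-4-ol
Product: 17 (3S)-3-(3-hydroxy-2,4,5-trimethoxyphenyl)-8-methoxychroman-7-ol (target)
Conditions: H2 (3 atm), 10% Pd/C, EtOH–EtOAc, AcOH (few vol %), rt
Reagents that add atoms: none
Why: Catalytic hydrogenolysis should cleave both O-benzyl ethers and the C4–OH bond, a benzylic C–O bond activated by the para C7 oxygen, without touching the C3–H bond, so the 3S centre is carried into the target.

**Compound list**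
1 | 2,4-difluoro-3-methoxybenzoic acid | COc1c(F)ccc(C(=O)O)c1F | starting material
2 | 2,4-difluoro-3-methoxybenzoyl chloride | COc1c(F)ccc(C(=O)Cl)c1F | intermediate
3 | 2,4,5-trimethoxybenzaldehyde | COc1cc(OC)c(C=O)cc1OC | starting material
4 | lithium (4-methylpiperazin-1-yl)(2,4,5-trimethoxyphenyl)methanolate (racemic) | [Li]OC(N1CCN(C)CC1)c1cc(OC)c(OC)cc1OC | intermediate
5 | 3-lithio derivative of 4 | [Li]OC(N1CCN(C)CC1)c1cc(OC)c(OC)c([Li])c1OC | intermediate
6 | 3-(dimethoxyboryl) derivative of 4 | [Li]OC(N1CCN(C)CC1)c1cc(OC)c(OC)c(B(OC)OC)c1OC | intermediate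
7 | 3-hydroxy-2,4,5-trimethoxybenzaldehyde | O=Cc1cc(OC)c(OC)c(O)c1OC | intermediate
8 | 3-(benzyloxy)-2,4,5-trimethoxybenzaldehyde | O=Cc1cc(OC)c(OC)c(OCc2ccccc2)c1OC | intermediate
9 | 1-[3-(benzyloxy)-2,4,5-trimethoxyphenyl]-2-methoxyethene (E/Z mixture) | COC=Cc1cc(OC)c(OC)c(OCc2ccccc2)c1OC | intermediate
10 | 2-[3-(benzyloxy)-2,4,5-trimethoxyphenyl]acetaldehyde | O=CCc1cc(OC)c(OC)c(OCc2ccccc2)c1OC | intermediate
11 | 2-[3-(benzyloxy)-2,4,5-trimethoxyphenyl]vinyl 2,4-difluoro-3-methoxybenzoate (E/Z) | COc1cc(C=COC(=O)c2ccc(F)c(OC)c2F)c(OC)c(OCc2ccccc2)c1OC | intermediate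
12 | 2-[3-(benzyloxy)-2,4,5-trimethoxyphenyl]-3-(2,4-difluoro-3-methoxyphenyl)-3-oxopropanal, drawn as the hydroxymethylene tautomer (present as cesium enolate) | COc1cc(C(=CO)C(=O)c2ccc(F)c(OC)c2F)c(OC)c(OCc2ccccc2)c1OC | intermediate
13 | 3-[3-(benzyloxy)-2,4,5-trimethoxyphenyl]-7-fluoro-8-methoxy-4H-chromen-4-one | COc1cc(C2=COc3c(ccc(F)c3OC)C2=O)c(OC)c(OCc2ccccc2)c1OC | intermediate
14 | 7-(benzyloxy)-3-[3-(benzyloxy)-2,4,5-trimethoxyphenyl]-8-methoxy-4H-chromen-4-one | COc1cc(C2=COc3c(ccc(OCc4ccccc4)c3OC)C2=O)c(OC)c(OCc2ccccc2)c1OC | intermediate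
15 | rac-7-(benzyloxy)-3-[3-(benzyloxy)-2,4,5-trimethoxyphenyl]-8-methoxychroman-4-one | COc1cc(C2COc3c(ccc(OCc4ccccc4)c3OC)C2=O)c(OC)c(OCc2ccccc2)c1OC | intermediate
16 | (3S,4S)-7-(benzyloxy)-3-[3-(benzyloxy)-2,4,5-trimethoxyphenyl]-8-methoxychroman-4-ol | COc1cc([C@H]2COc3c(ccc(OCc4ccccc4)c3OC)[C@H]2O)c(OC)c(OCc2ccccc2)c1OC | intermediate
17 | (3S)-3-(3-hydroxy-2,4,5-trimethoxyphenyl)-8-methoxychroman-7-ol | COc1cc([C@H]2COc3c(ccc(O)c3OC)C2)c(OC)c(O)c1OC | target

**Total step count:** 8. **Longest linear sequence:** 7 (steps 2–8, from 3).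

**Steps most likely to fail**

1. Step 5 (Proposed new method). The acyl group may stay on oxygen because the O-to-C transfer is too slow, or aldol self-condensation and deformylation may outrun ring closure. The fallback uses known chemistry, sets out from 10 and returns at 13. Aldehyde 10 is condensed with morpholine (toluene, molecular sieves) to 4-{(E)-2-[3-(benzyloxy)-2,4,5-trimethoxyphenyl]vinyl}morpholine F1. Its β-carbon is C-acylated by 2 (Et3N, toluene, 80 °C, enamine acylation) to 2-[3-(benzyloxy)-2,4,5-trimethoxyphenyl]-1-(2,4-difluoro-3-methoxyphenyl)-3-(morpholin-4-yl)prop-2-en-1-one F2. Aqueous HCl in THF hydrolyses F2 to 12, and K2CO3 in DMF at 80 °C closes the ring by fluoride displacement to 13. In this variant O1 comes from water.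

2. Step 6. Conjugate attack of the alkoxide at C2, followed by ring opening and loss of the C2 carbon, may outrun fluoride displacement at C7, which the neighbouring 8-methoxy group slows. The fallback brings in the C7 oxygen before ring C exists. It sets out from 2 (and 10) and returns at 14.
   - Benzyl alcohol (2 equiv) and KOtBu in THF/DMF at 0 °C convert 2 by esterification, and then by SNAr at the less hindered fluorine para to the ester, into benzyl 4-(benzyloxy)-2-fluoro-3-methoxybenzoate F3.
   - LiOH in aqueous THF gives 4-(benzyloxy)-2-fluoro-3-methoxybenzoic acid F4.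
   - Oxalyl chloride with cat. DMF gives 4-(benzyloxy)-2-fluoro-3-methoxybenzoyl chloride F5.
   - F5 and 10 under the conditions of step 5 should pass through 2-[3-(benzyloxy)-2,4,5-trimethoxyphenyl]vinyl 4-(benzyloxy)-2-fluoro-3-methoxybenzoate F6 and 3-[4-(benzyloxy)-2-fluoro-3-methoxyphenyl]-2-[3-(benzyloxy)-2,4,5-trimethoxyphenyl]-3-oxopropanal F7 to 14.

3. Step 8. Acid-assisted dehydration across C3–C4 followed by re-hydrogenation would erode the configuration at C3, and without acid the C4–O cleavage may stall. The fallback separates deoxygenation from debenzylation and avoids a C4 cation. It sets out from 16 and returns at 17.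
   - 1,1'-Thiocarbonyldiimidazole with DMAP in CH2Cl2 gives O-{(3S,4S)-7-(benzyloxy)-3-[3-(benzyloxy)-2,4,5-trimethoxyphenyl]-8-methoxychroman-4-yl} imidazole-1-carbothioate F8. Syn elimination is blocked here because C3–H is anti to the C4 oxygen.
   - Barton–McCombie reduction (Bu3SnH, AIBN, toluene, 90 °C) gives (3S)-7-(benzyloxy)-3-[3-(benzyloxy)-2,4,5-trimethoxyphenyl]-8-methoxychroman F9.
   - Neutral hydrogenolysis (H2, Pd/C, EtOAc) gives 17.

**Further compounds**
F1 | step 5 | 4-{(E)-2-[3-(benzyloxy)-2,4,5-trimethoxyphenyl]vinyl}morpholine | COc1cc(/C=C/N2CCOCC2)c(OC)c(OCc2ccccc2)c1OC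
F2 | step 5 | 2-[3-(benzyloxy)-2,4,5-trimethoxyphenyl]-1-(2,4-difluoro-3-methoxyphenyl)-3-(morpholin-4-yl)prop-2-en-1-one | COc1cc(C(=CN2CCOCC2)C(=O)c2ccc(F)c(OC)c2F)c(OC)c(OCc2ccccc2)c1OC
F3 | step 6 | benzyl 4-(benzyloxy)-2-fluoro-3-methoxybenzoate | O=C(OCc1ccccc1)c1ccc(OCc2ccccc2)c(OC)c1F
F4 | step 6 | 4-(benzyloxy)-2-fluoro-3-methoxybenzoic acid | O=C(O)c1ccc(OCc2ccccc2)c(OC)c1F
F5 | step 6 | 4-(benzyloxy)-2-fluoro-3-methoxybenzoyl chloride | O=C(Cl)c1ccc(OCc2ccccc2)c(OC)c1F
F6 | step 6 | 2-[3-(benzyloxy)-2,4,5-trimethoxyphenyl]vinyl 4-(benzyloxy)-2-fluoro-3-methoxybenzoate | COc1cc(C=COC(=O)c2ccc(OCc3ccccc3)c(OC)c2F)c(OC)c(OCc2ccccc2)c1OC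
F7 | step 6 | 3-[4-(benzyloxy)-2-fluoro-3-methoxyphenyl]-2-[3-(benzyloxy)-2,4,5-trimethoxyphenyl]-3-oxopropanal (hydroxymethylene tautomer) | COc1cc(C(=CO)C(=O)c2ccc(OCc3ccccc3)c(OC)c2F)c(OC)c(OCc2ccccc2)c1OC
F8 | step 8 | O-{(3S,4S)-7-(benzyloxy)-3-[3-(benzyloxy)-2,4,5-trimethoxyphenyl]-8-methoxychroman-4-yl} imidazole-1-carbothioate | COc1cc([C@H]2COc3c(ccc(OCc4ccccc4)c3OC)[C@H]2OC(=S)n2ccnc2)c(OC)c(OCc2ccccc2)c1OC
F9 | step 8 | (3S)-7-(benzyloxy)-3-[3-(benzyloxy)-2,4,5-trimethoxyphenyl]-8-methoxychroman | COc1cc([C@H]2COc3c(ccc(OCc4ccccc4)c3OC)C2)c(OC)c(OCc2ccccc2)c1OC
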